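**Retrosynthetic overview**
1. Target 12 ⇐ bis(1,1-dimethylallyl) ether 11 by one double aromatic Claisen rearrangement that makes both C-prenyl bonds last, with no protecting groups.
2. 11 ⇐ silyl enol ether 10 by Rubottom oxidation (C3–O bond, placed trans to the C2 aryl by substrate control).
3. 10 ⇐ (S)-flavanone 9 ⇐ chromone 4 + arylboronic acid 8 by Rh-catalysed enantioselective conjugate arylation (C2–aryl bond; sets C2).
4. 4 and 8 ⇐ 7-hydroxychromone (1) and 4-bromophenol (5), each O-alkylated with 3-chloro-3-methylbut-1-yne (2) and semihydrogenated.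
5. Ring order: none is built. The benzopyranone is bought intact, so there is no chalcone, no Claisen–Schmidt condensation and no ring closure.

Assumptions: compounds 1, 2 and 5 are catalogue chemicals. The (S)-biaryl bisphosphine is assumed to give the (2S)-flavanone (same sense as (S)-BINAP giving (S)-3-arylcyclohexanones); if the sense is opposite, the (R)-ligand is used.

**Step 1**
Reactants: 1, 7-hydroxy-4H-chromen-4-one; 2, 3-chloro-3-methylbut-1-yne
Product: 3, 7-[(2-methylbut-3-yn-2-yl)oxy]-4H-chromen-4-one
Conditions: K2CO3, KI, CuI (cat.), acetone, reflux, N2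
Reagents that add atoms: 3-chloro-3-methylbut-1-yne (2), C#CC(C)(C)Cl
Why: Cu-assisted O-alkylation of the only phenol by the tertiary propargylic chloride (standard aryl 1,1-dimethylpropargyl ether synthesis); the chromone tolerates K2CO3/acetone.

**Step 2**
Reactants: 3
Product: 4, 7-[(2-methylbut-3-en-2-yl)oxy]-4H-chromen-4-one
Conditions: H2 (1 atm), Lindlar catalyst, quinoline, EtOAc, rt, stopped at 1 equiv H2
Reagents that add atoms: none
Why: Lindlar semihydrogenation; the terminal alkyne is reduced far faster than the vinylogous-ester C2=C3 bond on the poisoned catalyst.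

**Step 3**
Reactants: 5, 4-bromophenol; 2, 3-chloro-3-methylbut-1-yne
Product: 6, 1-bromo-4-[(2-methylbut-3-yn-2-yl)oxy]benzene
Conditions: K2CO3, KI, CuI (cat.), acetone, reflux, N2
Reagents that add atoms: 3-chloro-3-methylbut-1-yne (2), C#CC(C)(C)Cl
Why: same Cu-assisted phenoxide O-propargylation as step 1; the aryl bromide is inert.

**Step 4**
Reactants: 6
Product: 7, 1-bromo-4-[(2-methylbut-3-en-2-yl)oxy]benzene
Conditions: H2 (1 atm), Lindlar catalyst, quinoline, EtOAc, rt
Reagents that add atoms: none
Why: Lindlar semihydrogenation; the poisoned Pd does not hydrogenolyse the aryl bromide at rt.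

**Step 5**
Reactants: 7
Product: 8, {4-[(2-methylbut-3-en-2-yl)oxy]phenyl}boronic acid
Conditions: n-BuLi, THF, −78 °C; B(OiPr)3, −78 °C → rt; sat. aq. NH4Cl
Reagents that add atoms: triisopropyl borate, CC(C)OB(OC(C)C)OC(C)C; water, O
Why: Br/Li exchange then borylation and mild hydrolysis; the tertiary allyl aryl ether is inert to ArLi at −78 °C and survives a near-neutral work-up.

**Step 6**
Reactants: 4; 8 (2.5 equiv)
Product: 9, (2S)-7-[(2-methylbut-3-en-2-yl)oxy]-2-{4-[(2-methylbut-3-en-2-yl)oxy]phenyl}-2,3-dihydro-4H-chromen-4-one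
Conditions: [Rh(OH)((S)-MeO-F12-BIPHEP)]2 (3 mol % Rh), PhMe/H2O 10:1, 30 °C, no added base
Reagents that add atoms: none (water supplies only the C3 proton)
Why: Hayashi–Miyaura Rh-catalysed asymmetric 1,4-addition, in which the ligand-controlled aryl-Rh insertion into C2=C3 sets C2 (S); base-free conditions avoid retro-oxa-Michael racemisation, and the hindered unactivated terminal alkenes do not compete with the enone.

**Step 7**
Reactants: 9
Product: 10, (2S)-7-[(2-methylbut-3-en-2-yl)oxy]-2-{4-[(2-methylbut-3-en-2-yl)oxy]phenyl}-4-[(trimethylsilyl)oxy]-2H-chromene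
Conditions: Et3N (2.5 equiv) then TMSOTf (1.3 equiv), CH2Cl2, −20 → 0 °C; pentane trituration, used crude
Reagents that add atoms: trimethylsilyl triflate, C[Si](C)(C)OS(=O)(=O)C(F)(F)F
Why: soft enolisation (silyl triflate/amine) forms the enol silane without a free enolate, so there is no E1cB ring opening and C2 is untouched; excess amine protects the acid-labile tertiary allyl ethers.

**Step 8**
Reactants: 10
Product: 11, (2R,3R)-3-hydroxy-7-[(2-methylbut-3-en-2-yl)oxy]-2-{4-[(2-methylbut-3-en-2-yl)oxy]phenyl}-2,3-dihydro-4H-chromen-4-one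
Conditions: DMDO (1.05 equiv, acetone), CH2Cl2, −78 → −40 °C; then citric acid, MeOH, 0 °C
Reagents that add atoms: dimethyldioxirane, CC1(C)OO1
Why: Rubottom oxidation, in which DMDO epoxidises the electron-rich enol silane on the face anti to the C2 aryl and collapse/desilylation gives the 2,3-trans ketol, setting C3 (R); the monosubstituted terminal alkenes do not react with 1 equiv DMDO at −78 °C.

**Step 9**
Reactants: 11
Product: 12, 3-hydroxyglabrol, (2R,3R)-3,7-dihydroxy-2-[4-hydroxy-3-(3-methylbut-2-en-1-yl)phenyl]-8-(3-methylbut-2-en-1-yl)-2,3-dihydro-4H-chromen-4-one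
Conditions: degassed m-xylene/N,N-diethylaniline 10:1, 135 °C, sealed tube, Ar, base-washed glassware
Reagents that add atoms: none
Why: double aromatic Claisen rearrangement ([3,3], then tautomerisation) turns each 1,1-dimethylallyl ether into an ortho-prenyl phenol; the B-ring ortho positions are equivalent and the A ring is expected to migrate mainly to C8 (the angular preference of 7-allyloxy benzopyranones, minor C6 isomer separable), while the neutral conditions leave C2 and C3 untouched and trans is the thermodynamic isomer.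

**Compound list**
1 | 7-hydroxy-4H-chromen-4-one | O=c1ccoc2cc(O)ccc12 | starting material
2 | 3-chloro-3-methylbut-1-yne | C#CC(C)(C)Cl | starting material
3 | 7-[(2-methylbut-3-yn-2-yl)oxy]-4H-chromen-4-one | O=c1ccoc2cc(OC(C)(C)C#C)ccc12 | intermediate
4 | 7-[(2-methylbut-3-en-2-yl)oxy]-4H-chromen-4-one | O=c1ccoc2cc(OC(C)(C)C=C)ccc12 | intermediate
5 | 4-bromophenol | Oc1ccc(Br)cc1 | starting material
6 | 1-bromo-4-[(2-methylbut-3-yn-2-yl)oxy]benzene | C#CC(C)(C)Oc1ccc(Br)cc1 | intermediate
7 | 1-bromo-4-[(2-methylbut-3-en-2-yl)oxy]benzene | C=CC(C)(C)Oc1ccc(Br)cc1 | intermediate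
8 | {4-[(2-methylbut-3-en-2-yl)oxy]phenyl}boronic acid | C=CC(C)(C)Oc1ccc(B(O)O)cc1 | intermediate
9 | (2S)-7-[(2-methylbut-3-en-2-yl)oxy]-2-{4-[(2-methylbut-3-en-2-yl)oxy]phenyl}-2,3-dihydro-4H-chromen-4-one | O=C1C[C@@H](c2ccc(OC(C)(C)C=C)cc2)Oc2cc(OC(C)(C)C=C)ccc12 | intermediate
10 | (2S)-7-[(2-methylbut-3-en-2-yl)oxy]-2-{4-[(2-methylbut-3-en-2-yl)oxy]phenyl}-4-[(trimethylsilyl)oxy]-2H-chromene | C[Si](C)(C)OC1=C[C@@H](c2ccc(OC(C)(C)C=C)cc2)Oc2cc(OC(C)(C)C=C)ccc12 | intermediate
11 | (2R,3R)-3-hydroxy-7-[(2-methylbut-3-en-2-yl)oxy]-2-{4-[(2-methylbut-3-en-2-yl)oxy]phenyl}-2,3-dihydro-4H-chromen-4-one | O=C1[C@H](O)[C@@H](c2ccc(OC(C)(C)C=C)cc2)Oc2cc(OC(C)(C)C=C)ccc12 | intermediate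
12 | 3-hydroxyglabrol, (2R,3R)-3,7-dihydroxy-2-[4-hydroxy-3-(3-methylbut-2-en-1-yl)phenyl]-8-(3-methylbut-2-en-1-yl)-2,3-dihydro-4H-chromen-4-one | CC(C)=CCc1cc([C@H]2Oc3c(ccc(O)c3CC=C(C)C)C(=O)[C@@H]2O)ccc1O | target

**Total step count:** 9
**Longest linear sequence:** 7 (steps 3–9, from 4-bromophenol)

**Three steps most likely to fail**
- **Step 9 (double Claisen).** Risks are C6 versus C8 migration on ring A, chroman formation from the o-prenylphenols, and thermal stress on the ketol. Fallback: replace the A-ring Claisen by cross-coupling. Iodinate 1 at C8 (NIS), carry it as the 7-O-MOM 8-iodochromone through the same Rh arylation and Rubottom sequence, then install the prenyl group by Suzuki–Miyaura coupling with prenyl-Bpin. The regiochemically unambiguous B-ring Claisen is kept.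
- **Step 6 (Rh conjugate arylation).** The 7-alkoxy group deactivates the chromone, and ee can erode through ring opening. Fallback: make racemic 9 through the more electrophilic 4-silyloxybenzopyrylium (4 + TBSOTf, then the arylzinc from 7, then hydrolysis). Then resolve by asymmetric transfer hydrogenation (Ru–TsDPEN, HCO2H/Et3N), with the catalyst enantiomer chosen to reduce (2R)-9 to the cis-flavan-4-ol and leave (S)-9.
- **Step 7 (enol silane formation).** The tertiary allyl aryl ethers may ionise with TMSOTf, and 10 is hydrolytically labile. Fallback: change the order. Use TBS-protected phenols (7-OTBS chromone and 4-TBSO-phenylboronic acid) for the Rh arylation and Rubottom steps, so no alkenes or acid-labile ethers are present. Then desilylate and install both 1,1-dimethylallyl ethers on the dihydroflavonol by neutral Pd(0)-catalysed O-allylation with a 2-methylbut-3-en-2-yl carbonate. C2 lability is harmless at that stage because C3 is fixed and trans is thermodynamic. Finish with the same double Claisen.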